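**Retrosynthetic overview**
1. (+)-Boehmenan X ⇐ global desilylation of its tris-TIPS ether ⇐ carbodiimide esterification of the C3–CH2OH with TIPS-p-coumaric acid.
2. Key late union: B-alkyl Suzuki–Miyaura coupling of the (2R,3S)-5-bromodihydrobenzofuran core alcohol with the 9-BBN adduct of allyl TIPS-ferulate, two halves of comparable size; it forms the aryl–CH2 bond of the propyl linker with the ferulate ester already in place.
3. Core ⇐ Evans syn-aldol of a ring-A arylacetyl imide [(R)-4-benzyl-2-oxazolidinone] with TIPS-vanillin (sets C3), LiBH4 cleavage, then acid-mediated MOM loss and benzylic SN1 O-cyclisation (sets C2 trans).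
4. Building blocks: catechol → guaiacol → 4-bromoguaiacol feeds ring A (O-allylation, Claisen, MOM, oxidative cleavage), ring B (TIPS, Br/Li, DMF) and the ferulate (Heck with acrylic acid, allyl ester); 4-iodophenol plus acrylic acid gives the coumarate.
5. Ring formation: all benzene rings are bought; the only ring made is the dihydrofuran (O1–C2 closure, step 11), before the fragment coupling.

Assumption: the SMILES encodes the (2R,3S)-trans-dihydrobenzofuran with both cinnamate double bonds E; compounds carried on crude within one operation are treated as not isolated.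

**Route**

Step 1
Reactants: 1 catechol
Product: 2 guaiacol (2-methoxyphenol)
Conditions: MeI (1.0 equiv), K2CO3 (1.0 equiv), acetone, reflux
Reagents that add atoms: iodomethane, CI
Why: Williamson mono-O-methylation of the catechol monoanion; veratrole and unreacted catechol are removed by base extraction and distillation.

Step 2
Reactants: 2 guaiacol
Product: 3 4-bromo-2-methoxyphenol
Conditions: NBS (1.0 equiv), MeCN, 0 °C to rt
Reagents that add atoms: N-bromosuccinimide, O=C1CCC(=O)N1Br
Why: Electrophilic aromatic bromination in which the free OH is the stronger director, so bromine enters para to it.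

Step 3
Reactants: 3 4-bromo-2-methoxyphenol; 4 allyl bromide
Product: 5 1-(allyloxy)-4-bromo-2-methoxybenzene
Conditions: K2CO3, acetone, reflux
Reagents that add atoms: none
Why: Williamson ether synthesis on the phenoxide with a reactive allylic halide.

Step 4
Reactants: 5 1-(allyloxy)-4-bromo-2-methoxybenzene
Product: 6 2-allyl-4-bromo-6-methoxyphenol
Conditions: PhNEt2, 195 °C
Reagents that add atoms: none
Why: Aromatic Claisen [3,3]-rearrangement; the para position is blocked by Br and one ortho position by OMe, so allyl lands only on the free ortho carbon.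

Step 5
Reactants: 6 2-allyl-4-bromo-6-methoxyphenol
Product: 7 1-allyl-5-bromo-3-methoxy-2-(methoxymethoxy)benzene
Conditions: NaH, DMF, 0 °C; MOMCl, 0 °C to rt
Reagents that add atoms: chloromethyl methyl ether, COCCl
Why: O-alkylation of the hindered sodium phenoxide gives a MOM ether that survives oxidation, acylation and boron enolisation and is later removed by acid.

Step 6
Reactants: 7 1-allyl-5-bromo-3-methoxy-2-(methoxymethoxy)benzene
Product: 10 2-[5-bromo-3-methoxy-2-(methoxymethoxy)phenyl]acetic acid, via vicinal diol 8 (not isolated), via arylacetaldehyde 9 (not isolated)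
Conditions: OsO4 (2 mol%), NaIO4, 2,6-lutidine, dioxane/H2O, rt; crude aldehyde, then NaClO2, NaH2PO4, 2-methyl-2-butene, t-BuOH/H2O, 0 °C to rt
Reagents that add atoms: osmium tetroxide, O=[Os](=O)(=O)=O (oxygens of diol 8 and the aldehyde oxygen, re-supplied by sodium periodate, [Na+].[O-]I(=O)(=O)=O); sodium chlorite, [Na+].[O-]Cl=O (second carboxyl oxygen)
Why: Lemieux–Johnson cleavage of the terminal alkene followed directly by Pinnick oxidation avoids handling the enolisable arylacetaldehyde and leaves the aryl bromide, MOM ether and arene untouched.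

Step 7
Reactants: 10 2-[5-bromo-3-methoxy-2-(methoxymethoxy)phenyl]acetic acid
Product: 12 (R)-4-benzyl-3-{[5-bromo-3-methoxy-2-(methoxymethoxy)phenyl]acetyl}oxazolidin-2-one, via mixed pivalic anhydride 11 (not isolated)
Conditions: PivCl, Et3N, THF, −20 °C; then (R)-4-benzyl-2-oxazolidinone, LiCl, −20 °C to rt
Reagents that add atoms: (R)-4-benzyl-2-oxazolidinone, O=C1N[C@H](Cc2ccccc2)CO1; pivaloyl chloride, CC(C)(C)C(Cl)=O (in intermediate 11 only)
Why: Mixed-anhydride N-acylation of the Evans auxiliary under LiCl/Et3N conditions needs no organolithium, so the aryl bromide is safe.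

Step 8
Reactants: 3 4-bromo-2-methoxyphenol
Product: 13 (4-bromo-2-methoxyphenoxy)triisopropylsilane
Conditions: TIPSCl, imidazole, DMF, rt
Reagents that add atoms: chlorotriisopropylsilane, CC(C)[Si](Cl)(C(C)C)C(C)C
Why: Imidazole-promoted phenol silylation; the aryl TIPS ether tolerates n-BuLi, boron enolates, hydride, HCl/MeOH and mild aqueous base, and is removed by fluoride at the end.

Step 9
Reactants: 13 (4-bromo-2-methoxyphenoxy)triisopropylsilane
Product: 15 3-methoxy-4-(triisopropylsilyloxy)benzaldehyde, via aryllithium 14 (not isolated)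
Conditions: n-BuLi, THF, −78 °C; DMF, −78 to 0 °C; 1 M HCl quench
Reagents that add atoms: N,N-dimethylformamide, CN(C)C=O (formyl carbon and oxygen); n-butyllithium, [Li]CCCC (lithium of intermediate 14 only)
Why: Fast bromine–lithium exchange followed by Bouveault-type formylation of the aryllithium with DMF.

Step 10
Reactants: 12 (R)-4-benzyl-3-{[5-bromo-3-methoxy-2-(methoxymethoxy)phenyl]acetyl}oxazolidin-2-one; 15 3-methoxy-4-(triisopropylsilyloxy)benzaldehyde
Product: 18 (4R)-4-benzyl-3-[(2R,3R)-2-[5-bromo-3-methoxy-2-(methoxymethoxy)phenyl]-3-hydroxy-3-(3-methoxy-4-triisopropylsilyloxyphenyl)propanoyl]oxazolidin-2-one, via Z-boron enolate 16 (not isolated), via boron aldolate 17 (not isolated)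
Conditions: Bu2BOTf, i-Pr2NEt, CH2Cl2, −78 to 0 °C; 15, −78 to 0 °C; pH 7 buffer, MeOH, 30% H2O2, 0 °C
Reagents that add atoms: dibutylboron triflate, CCCCB(CCCC)OS(=O)(=O)C(F)(F)F (Bu2B of intermediates 16 and 17 only; no reagent atoms in 18)
Why: Evans syn-aldol through the Z-boron enolate and a dipole-minimised Zimmerman–Traxler chair, in which the (R)-benzyl auxiliary directs the aldehyde to one enolate face and sets the α-carbon (future C3) as 2R, with the carbinol 3R.

Step 11
Reactants: 18 (4R)-4-benzyl-3-[(2R,3R)-2-[5-bromo-3-methoxy-2-(methoxymethoxy)phenyl]-3-hydroxy-3-(3-methoxy-4-triisopropylsilyloxyphenyl)propanoyl]oxazolidin-2-one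
Product: 21 [(2R,3S)-5-bromo-7-methoxy-2-(3-methoxy-4-triisopropylsilyloxyphenyl)-2,3-dihydro-1-benzofuran-3-yl]methanol, via MOM diol 19 (not isolated), via phenol diol 20 (not isolated)
Conditions: LiBH4, MeOH (1 equiv), THF, 0 °C; then MeOH, conc. HCl to ca. 1 M, 45 °C
Reagents that add atoms: none
Why: Reductive cleavage of the imide gives the 1,3-diol without touching the α-centre, and acid then removes the MOM group and ionises the p-silyloxybenzylic alcohol so the ring-A phenol closes the five-membered ring by SN1 etherification, giving the thermodynamically preferred trans ring (C2 = R, dictated by C3 = S).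

Step 12
Reactants: 13 (4-bromo-2-methoxyphenoxy)triisopropylsilane; 22 acrylic acid
Product: 23 (E)-3-(3-methoxy-4-triisopropylsilyloxyphenyl)acrylic acid
Conditions: Pd(OAc)2 (3 mol%), P(o-tol)3 (6 mol%), Et3N, DMF, 100 °C; acidic work-up
Reagents that add atoms: none
Why: Mizoroki–Heck arylation of acrylate at the β-carbon with syn β-hydride elimination gives only the E-cinnamic acid.

Step 13
Reactants: 23 (E)-3-(3-methoxy-4-triisopropylsilyloxyphenyl)acrylic acid; 4 allyl bromide
Product: 24 allyl (E)-3-(3-methoxy-4-triisopropylsilyloxyphenyl)acrylate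
Conditions: KHCO3, DMF, rt
Reagents that add atoms: none
Why: SN2 O-alkylation of the carboxylate under weakly basic conditions that leave the aryl silyl ether intact.

Step 14
Reactants: 24 allyl (E)-3-(3-methoxy-4-triisopropylsilyloxyphenyl)acrylate; 21 [(2R,3S)-5-bromo-7-methoxy-2-(3-methoxy-4-triisopropylsilyloxyphenyl)-2,3-dihydro-1-benzofuran-3-yl]methanol
Product: 26 3-[(2R,3S)-3-(hydroxymethyl)-7-methoxy-2-(3-methoxy-4-triisopropylsilyloxyphenyl)-2,3-dihydro-1-benzofuran-5-yl]propyl (E)-3-(3-methoxy-4-triisopropylsilyloxyphenyl)acrylate, via B-alkyl-9-BBN 25 (not isolated)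
Conditions: 24 (1.4 equiv), 9-BBN, THF, 0 °C to rt; then 21, Pd(OAc)2 (5 mol%), SPhos (10 mol%), K3PO4·H2O, THF/H2O, 45 °C
Reagents that add atoms: 9-borabicyclo[3.3.1]nonane, B1C2CCCC1CCC2 (boron unit of intermediate 25 only; no reagent atoms in 26)
Why: 9-BBN hydroborates the terminal allyl alkene anti-Markovnikov far faster than the conjugated cinnamate, and the resulting primary alkylborane undergoes B-alkyl Suzuki–Miyaura coupling with the aryl bromide under mild phosphate conditions that spare the ester, the silyl ethers and both stereocentres.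

Step 15
Reactants: 27 4-iodophenol
Product: 28 (4-iodophenoxy)triisopropylsilane
Conditions: TIPSCl, imidazole, DMF, rt
Reagents that add atoms: chlorotriisopropylsilane, CC(C)[Si](Cl)(C(C)C)C(C)C
Why: Standard imidazole-promoted silylation of the phenol.

Step 16
Reactants: 28 (4-iodophenoxy)triisopropylsilane; 22 acrylic acid
Product: 29 (E)-3-(4-triisopropylsilyloxyphenyl)acrylic acid
Conditions: Pd(OAc)2 (2 mol%), Et3N, DMF, 80 °C; acidic work-up
Reagents that add atoms: none
Why: Ligand-free Mizoroki–Heck reaction of the aryl iodide with acrylate gives the E-cinnamic acid.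

Step 17
Reactants: 26 3-[(2R,3S)-3-(hydroxymethyl)-7-methoxy-2-(3-methoxy-4-triisopropylsilyloxyphenyl)-2,3-dihydro-1-benzofuran-5-yl]propyl (E)-3-(3-methoxy-4-triisopropylsilyloxyphenyl)acrylate; 29 (E)-3-(4-triisopropylsilyloxyphenyl)acrylic acid
Product: 30 tris-TIPS boehmenan X, {(2R,3S)-7-methoxy-2-(3-methoxy-4-triisopropylsilyloxyphenyl)-5-[3-({(E)-3-(3-methoxy-4-triisopropylsilyloxyphenyl)acryloyl}oxy)propyl]-2,3-dihydro-1-benzofuran-3-yl}methyl (E)-3-(4-triisopropylsilyloxyphenyl)acrylate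
Conditions: EDC·HCl, DMAP, CH2Cl2, 0 °C to rt
Reagents that add atoms: none
Why: Steglich-type carbodiimide/DMAP esterification of the only free hydroxyl; the phenols are all silylated, so no competing acylation occurs.

Step 18
Reactants: 30 tris-TIPS boehmenan X
Product: 31 (+)-boehmenan X
Conditions: TBAF (3.6 equiv), AcOH (3.6 equiv), THF, 0 °C to rt
Reagents that add atoms: none
Why: Fluoride-mediated cleavage of the three aryl silyl ethers, buffered with acetic acid so that no free phenoxide can open the dihydrofuran via a quinone methide or attack the two cinnamate esters.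

**Compound list**
1 | catechol | Oc1ccccc1O | starting material
2 | guaiacol (2-methoxyphenol) | COc1ccccc1O | intermediate
3 | 4-bromo-2-methoxyphenol | COc1cc(Br)ccc1O | intermediate
4 | allyl bromide | C=CCBr | starting material
5 | 1-(allyloxy)-4-bromo-2-methoxybenzene | COc1cc(Br)ccc1OCC=C | intermediate
6 | 2-allyl-4-bromo-6-methoxyphenol | COc1cc(Br)cc(CC=C)c1O | intermediate
7 | 1-allyl-5-bromo-3-methoxy-2-(methoxymethoxy)benzene | COCOc1c(CC=C)cc(Br)cc1OC | intermediate
8 | 3-[5-bromo-3-methoxy-2-(methoxymethoxy)phenyl]propane-1,2-diol (racemic; not isolated) | COCOc1c(CC(O)CO)cc(Br)cc1OC | intermediate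
9 | 2-[5-bromo-3-methoxy-2-(methoxymethoxy)phenyl]acetaldehyde (not isolated) | COCOc1c(CC=O)cc(Br)cc1OC | intermediate
10 | 2-[5-bromo-3-methoxy-2-(methoxymethoxy)phenyl]acetic acid | COCOc1c(CC(=O)O)cc(Br)cc1OC | intermediate
11 | mixed pivalic anhydride of 10 (not isolated) | COCOc1c(CC(=O)OC(=O)C(C)(C)C)cc(Br)cc1OC | intermediate
12 | (R)-4-benzyl-3-{[5-bromo-3-methoxy-2-(methoxymethoxy)phenyl]acetyl}oxazolidin-2-one | COCOc1c(CC(=O)N2[C@H](Cc3ccccc3)COC2=O)cc(Br)cc1OC | intermediate
13 | (4-bromo-2-methoxyphenoxy)triisopropylsilane | COc1cc(Br)ccc1O[Si](C(C)C)(C(C)C)C(C)C | intermediate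
14 | [3-methoxy-4-(triisopropylsilyloxy)phenyl]lithium (not isolated) | COc1cc([Li])ccc1O[Si](C(C)C)(C(C)C)C(C)C | intermediate
15 | 3-methoxy-4-(triisopropylsilyloxy)benzaldehyde | COc1cc(C=O)ccc1O[Si](C(C)C)(C(C)C)C(C)C | intermediate
16 | (Z)-dibutylboron enolate of 12 (not isolated) | CCCCB(CCCC)O/C(=C\c1cc(Br)cc(OC)c1OCOC)N1[C@H](Cc2ccccc2)COC1=O | intermediate
17 | O-dibutylboryl aldolate of 18 (not isolated) | O=C([C@H](c1cc(Br)cc(OC)c1OCOC)[C@@H](OB(CCCC)CCCC)c1ccc(O[Si](C(C)C)(C(C)C)C(C)C)c(OC)c1)N1[C@H](Cc2ccccc2)COC1=O | intermediate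
18 | (4R)-4-benzyl-3-[(2R,3R)-2-[5-bromo-3-methoxy-2-(methoxymethoxy)phenyl]-3-hydroxy-3-(3-methoxy-4-triisopropylsilyloxyphenyl)propanoyl]oxazolidin-2-one | O=C([C@H](c1cc(Br)cc(OC)c1OCOC)[C@@H](O)c1ccc(O[Si](C(C)C)(C(C)C)C(C)C)c(OC)c1)N1[C@H](Cc2ccccc2)COC1=O | intermediate
19 | (1R,2S)-2-[5-bromo-3-methoxy-2-(methoxymethoxy)phenyl]-1-(3-methoxy-4-triisopropylsilyloxyphenyl)propane-1,3-diol (not isolated) | OC[C@H](c1cc(Br)cc(OC)c1OCOC)[C@@H](O)c1ccc(O[Si](C(C)C)(C(C)C)C(C)C)c(OC)c1 | intermediate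
20 | (1R,2S)-2-(5-bromo-2-hydroxy-3-methoxyphenyl)-1-(3-methoxy-4-triisopropylsilyloxyphenyl)propane-1,3-diol (not isolated) | OC[C@H](c1cc(Br)cc(OC)c1O)[C@@H](O)c1ccc(O[Si](C(C)C)(C(C)C)C(C)C)c(OC)c1 | intermediate
21 | [(2R,3S)-5-bromo-7-methoxy-2-(3-methoxy-4-triisopropylsilyloxyphenyl)-2,3-dihydro-1-benzofuran-3-yl]methanol | Brc1cc(OC)c2c(c1)[C@@H](CO)[C@H](c1ccc(O[Si](C(C)C)(C(C)C)C(C)C)c(OC)c1)O2 | intermediate
22 | acrylic acid | C=CC(=O)O | starting material
23 | (E)-3-(3-methoxy-4-triisopropylsilyloxyphenyl)acrylic acid | COc1cc(/C=C/C(=O)O)ccc1O[Si](C(C)C)(C(C)C)C(C)C | intermediate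
24 | allyl (E)-3-(3-methoxy-4-triisopropylsilyloxyphenyl)acrylate | COc1cc(/C=C/C(=O)OCC=C)ccc1O[Si](C(C)C)(C(C)C)C(C)C | intermediate
25 | 3-(9-borabicyclo[3.3.1]nonan-9-yl)propyl (E)-3-(3-methoxy-4-triisopropylsilyloxyphenyl)acrylate (not isolated) | COc1cc(/C=C/C(=O)OCCCB2C3CCCC2CCC3)ccc1O[Si](C(C)C)(C(C)C)C(C)C | intermediate
26 | 3-[(2R,3S)-3-(hydroxymethyl)-7-methoxy-2-(3-methoxy-4-triisopropylsilyloxyphenyl)-2,3-dihydro-1-benzofuran-5-yl]propyl (E)-3-(3-methoxy-4-triisopropylsilyloxyphenyl)acrylate | COc1cc(/C=C/C(=O)OCCCc2cc(OC)c3c(c2)[C@@H](CO)[C@H](c2ccc(O[Si](C(C)C)(C(C)C)C(C)C)c(OC)c2)O3)ccc1O[Si](C(C)C)(C(C)C)C(C)C | intermediate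
27 | 4-iodophenol | Oc1ccc(I)cc1 | starting material
28 | (4-iodophenoxy)triisopropylsilane | CC(C)[Si](Oc1ccc(I)cc1)(C(C)C)C(C)C | intermediate
29 | (E)-3-(4-triisopropylsilyloxyphenyl)acrylic acid | OC(=O)/C=C/c1ccc(O[Si](C(C)C)(C(C)C)C(C)C)cc1 | intermediate
30 | tris-TIPS boehmenan X | COc1cc(/C=C/C(=O)OCCCc2cc(OC)c3c(c2)[C@@H](COC(=O)/C=C/c2ccc(O[Si](C(C)C)(C(C)C)C(C)C)cc2)[C@H](c2ccc(O[Si](C(C)C)(C(C)C)C(C)C)c(OC)c2)O3)ccc1O[Si](C(C)C)(C(C)C)C(C)C | intermediate
31 | (+)-boehmenan X, (2R,3S) | COc1cc(/C=C/C(=O)OCCCc2cc(OC)c3c(c2)[C@@H](COC(=O)/C=C/c2ccc(O)cc2)[C@H](c2ccc(O)c(OC)c2)O3)ccc1O | target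

**Step count**
Total steps: 18. Longest linear sequence: 12 steps (1, 2, 3, 4, 5, 6, 7, 10, 11, 14, 17, 18).

**Three steps most likely to fail**

Step 10 (Evans aldol). The α-aryl-β-aryl-β-hydroxy imide is prone to retro-aldol, and the electron-rich aldehyde is a sluggish electrophile. The fallback sets out from acid 10 and aldehyde 15 and comes back at 21. It replaces the reversible aldol by an irreversible enolate alkylation with an oxocarbenium ion. Acid 10 is loaded onto the antipodal auxiliary (PivCl, Et3N, then (S)-4-benzyl-2-oxazolidinone, LiCl) to give the (4S)-imide F1. Aldehyde 15 is converted with HC(OMe)3 and catalytic PPTS in MeOH into the dimethyl acetal F2. The chlorotitanium enolate of F1 (TiCl4, i-Pr2NEt, CH2Cl2, −78 °C) is treated with F2 (SnCl4 added if the acetal needs further activation). The chelated enolate is attacked anti to the benzyl group, the face opposite to that used by the boron aldol, which is why the other auxiliary enantiomer is needed. This gives the β-methoxy imide F3 with the same (2R) α-centre; the configuration at the methoxy carbon is irrelevant. LiBH4 (THF, 0 °C) gives the methoxy alcohol F4, which cannot undergo retro-aldol. HCl/MeOH at 45 °C removes the MOM group and ionises the benzylic methyl ether, closing the ring to 21.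

Step 11 (reduction and acid ring closure in one operation). Hydride or alkoxide may trigger retro-aldol of the free β-hydroxy imide before the auxiliary is cleaved. The fallback sets out from 18 and comes back at 21. The aldol hydroxyl is first capped (TESOTf, 2,6-lutidine, CH2Cl2, −78 °C) to give the triethylsilyl ether F5. LiBH4 reduction then gives the mono-protected primary alcohol F6, which is isolated and purified away from the auxiliary. HCl/MeOH at 45 °C strips the TES and MOM groups and closes the trans ring by the same benzylic SN1 etherification to give 21.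

Step 14 (hydroboration and B-alkyl Suzuki coupling). 9-BBN may partly reduce the cinnamate or add at the internal allyl carbon, and the electron-rich aryl bromide may couple slowly under conditions mild enough for the ester. The fallback sets out from 21 (using 29 and 23) and comes back at 30. It drops the fragment coupling in favour of installing the propyl linker on the core and esterifying afterwards. Alcohol 21 is esterified with 29 (EDC·HCl, DMAP, CH2Cl2) to give the bromo coumarate F7. Base-free Stille allylation (allyltributylstannane, Pd(PPh3)4, toluene, 100 °C) gives the 5-allyl compound F8. Hydroboration with 9-BBN (THF, 0 °C) and NaBO3·4H2O oxidation gives the 3-hydroxypropyl compound F9. EDC/DMAP esterification of F9 with 23 gives 30.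

**Further compounds**
F1 | step 10 | (S)-4-benzyl-3-{[5-bromo-3-methoxy-2-(methoxymethoxy)phenyl]acetyl}oxazolidin-2-one | COCOc1c(CC(=O)N2[C@@H](Cc3ccccc3)COC2=O)cc(Br)cc1OC
F2 | step 10 | [4-(dimethoxymethyl)-2-methoxyphenoxy]triisopropylsilane | COc1cc(C(OC)OC)ccc1O[Si](C(C)C)(C(C)C)C(C)C
F3 | step 10 | (4S)-4-benzyl-3-[(2R)-2-[5-bromo-3-methoxy-2-(methoxymethoxy)phenyl]-3-methoxy-3-(3-methoxy-4-triisopropylsilyloxyphenyl)propanoyl]oxazolidin-2-one (C3 epimers) | O=C([C@H](c1cc(Br)cc(OC)c1OCOC)C(OC)c1ccc(O[Si](C(C)C)(C(C)C)C(C)C)c(OC)c1)N1[C@@H](Cc2ccccc2)COC1=O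
F4 | step 10 | (2S)-2-[5-bromo-3-methoxy-2-(methoxymethoxy)phenyl]-3-methoxy-3-(3-methoxy-4-triisopropylsilyloxyphenyl)propan-1-ol (C3 epimers) | OC[C@H](c1cc(Br)cc(OC)c1OCOC)C(OC)c1ccc(O[Si](C(C)C)(C(C)C)C(C)C)c(OC)c1
F5 | step 11 | (4R)-4-benzyl-3-[(2R,3R)-2-[5-bromo-3-methoxy-2-(methoxymethoxy)phenyl]-3-(3-methoxy-4-triisopropylsilyloxyphenyl)-3-(triethylsilyloxy)propanoyl]oxazolidin-2-one | O=C([C@H](c1cc(Br)cc(OC)c1OCOC)[C@@H](O[Si](CC)(CC)CC)c1ccc(O[Si](C(C)C)(C(C)C)C(C)C)c(OC)c1)N1[C@H](Cc2ccccc2)COC1=O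
F6 | step 11 | (2S,3R)-2-[5-bromo-3-methoxy-2-(methoxymethoxy)phenyl]-3-(3-methoxy-4-triisopropylsilyloxyphenyl)-3-(triethylsilyloxy)propan-1-ol | OC[C@H](c1cc(Br)cc(OC)c1OCOC)[C@@H](O[Si](CC)(CC)CC)c1ccc(O[Si](C(C)C)(C(C)C)C(C)C)c(OC)c1
F7 | step 14 | [(2R,3S)-5-bromo-7-methoxy-2-(3-methoxy-4-triisopropylsilyloxyphenyl)-2,3-dihydro-1-benzofuran-3-yl]methyl (E)-3-(4-triisopropylsilyloxyphenyl)acrylate | Brc1cc(OC)c2c(c1)[C@@H](COC(=O)/C=C/c1ccc(O[Si](C(C)C)(C(C)C)C(C)C)cc1)[C@H](c1ccc(O[Si](C(C)C)(C(C)C)C(C)C)c(OC)c1)O2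
F8 | step 14 | [(2R,3S)-5-allyl-7-methoxy-2-(3-methoxy-4-triisopropylsilyloxyphenyl)-2,3-dihydro-1-benzofuran-3-yl]methyl (E)-3-(4-triisopropylsilyloxyphenyl)acrylate | C=CCc1cc(OC)c2c(c1)[C@@H](COC(=O)/C=C/c1ccc(O[Si](C(C)C)(C(C)C)C(C)C)cc1)[C@H](c1ccc(O[Si](C(C)C)(C(C)C)C(C)C)c(OC)c1)O2
F9 | step 14 | [(2R,3S)-5-(3-hydroxypropyl)-7-methoxy-2-(3-methoxy-4-triisopropylsilyloxyphenyl)-2,3-dihydro-1-benzofuran-3-yl]methyl (E)-3-(4-triisopropylsilyloxyphenyl)acrylate | OCCCc1cc(OC)c2c(c1)[C@@H](COC(=O)/C=C/c1ccc(O[Si](C(C)C)(C(C)C)C(C)C)cc1)[C@H](c1ccc(O[Si](C(C)C)(C(C)C)C(C)C)c(OC)c1)O2
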